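## Structural features

The target is a monoacylphloroglucinol: a single benzene ring with hydroxyl groups on C2', C4' and C6', whose C1' carries the ketone carbon C1 of an unbranched sixteen-carbon chain. From C1 the chain runs through eleven unfunctionalised methylenes, C2 to C12, to the secondary carbinol C13 and ends in the propyl group C14–C16. C13 is the only stereocentre, has the S configuration and has no stereogenic neighbour; its two carbon substituents, propyl and a long methylene chain, differ only in length. The fragile parts are the electron-rich triphenol, which is easily oxidised (in air as a phenolate, and certainly at an anode) and can be substituted a second time, and the C13–O bond, which must be neither acylated nor ionised when the ring is attached under Lewis acid. The real difficulty lies in the chain: a C13 ketone flanked by two nearly identical alkyl groups cannot be reduced with useful enantioselectivity, so C13 must be created next to a directing carbonyl group and then joined to a long chain through an sp3–sp3 bond between two methylenes that offer no handle. The key step exploits that pair of methylenes, C11 and C12: with a carboxyl group imagined on each, C13 becomes the β-carbon of a 3-hydroxy acid, and the C11–C12 bond arises from two primary radicals while C13 stays one atom away from the reacting centre.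

## Logic of the disconnections

13 ⇒ 12. An acetyl group is placed on O13. The cut is at the acyl–oxygen bond, not at C13–O, so the stereocentre is not involved. Nothing is gained in skeleton, but the masked hydroxyl is what makes the preceding acylation clean. The forward step must remove a secondary acetate without harming the aryl ketone or the oxidisable triphenol, which calls for methanolysis under inert gas.

12 ⇒ 9 + 10 (through 11). The C1–C1' bond is cut. The three ring CH positions of 10 are equivalent, so no regiochemical question arises, and the whole arene is bought. What remains is an aliphatic acid with one stereocentre. The forward step must give C-acylation over O-acylation and one acylation, not two, and must leave the C13–O bond intact. A free hydroxyl at C13 would esterify the activated carboxyl group and could ionise under the Lewis acid, hence the acetate in 9 and a reaction at or below room temperature.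

9 ⇒ 8. The tert-butyl–oxygen bond of the C1 ester is cut. The carboxyl end must pass the electrolysis as an ester and must then be freed while the C13 acetate stays. A methyl ester could only be hydrolysed together with the acetate, so the half ester is designed as a tert-butyl ester, which acid removes and to which the acetate is inert. The demand on the forward step is small: acidolysis with no ionisation at C13.

8 ⇒ 5 + 7. The C11–C12 bond is cut and one carboxyl carbon is added to each end. This is the only cut that turns C13 into the β-position of a carboxylic acid while leaving the rest as a derivative of the symmetrical 6. The gain is large, since one step joins a C6 and a C12 building block. The forward step must discharge both acids together, let the primary radicals couple instead of being oxidised further, allow separation of 8 from the two symmetrical dimers, and leave both ester groups and C13 alone. For that reason O13 is acetylated (a free β-hydroxy acid is a poor substrate) and C1 bears an ester that is inert at the anode.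

7 ⇒ 6. One ester C–O bond is cut, leading to a cheap symmetrical diacid. The demand is mono-functionalisation, which is statistical and settled by separation and recycling.

5 ⇒ 3 (through 4) ⇒ 2. The acetyl–oxygen bond and the methyl ester are cut in turn; both are functional-group changes that leave C3 untouched. The acetylation must not trigger β-elimination, so it is run without base.

2 ⇒ 1. The C3–H and O–H bonds are removed, which traces the stereocentre back to a prochiral β-keto ester. The forward step must select one face of the ketone, and chelation of the keto ester to a BINAP–ruthenium catalyst does this. The descriptor stays S from 2 to 13 because the priority order O > carboxyl-side carbon > propyl > H is the same at every stage.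

## Other disconnections considered

Alternative 1: The cut runs through the benzene ring, between the acyl-bearing carbon and a hydroxylated neighbour, and unfolds the arene into the open-chain trioxo ester A2, methyl (19S)-19-[(tert-butyldimethylsilyl)oxy]-3,5,7-trioxodocosanoate. In the forward step Mg(OCH3)2 in methanol would hold the chain as a magnesium chelate, C6 would attack the ester carbon in a Claisen (Dieckmann-type) condensation, and enolisation would aromatise the ring to A1, (13S)-13-[(tert-butyldimethylsilyl)oxy]-1-(2,4,6-trihydroxyphenyl)hexadecan-1-one.
- In its favour: the acyl group is in place when the ring forms, no Lewis-acid acylation is needed, and only a desilylation follows.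
- Against it here: A2 contains the same C13-oxygenated C16 acyl chain as 9, so the chain problem is untouched and two further C–C bond formations are spent on a ring that 10 supplies directly. A2 can also close by aldol condensation to a resorcylate or lactonise to a pyrone, and its assembly needs polyanion chemistry.
- Comparison: on structure it is the equal of the chosen plan, since both carry C13 in from outside. On exposure of the C13–O bond it is the better, because that bond never meets AlCl3. On mechanism it carries a mode-of-cyclisation risk that the chosen plan does not have, and on step economy it is clearly longer.

Alternative 2: The cut is at C10–C11, combined with a ring-opening that generates the C1 ketone. The tertiary alcohol A4, 1-(2,4,6-trimethoxyphenyl)cyclodecan-1-ol, would be oxidised by an excited photocatalyst to an alkoxy radical; β-scission would give the aryl ketone and a primary C10 radical, which would add (Giese addition) to A5, hex-1-en-3-one, to give the diketone A3, 1-(2,4,6-trimethoxyphenyl)hexadecane-1,13-dione.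
- In its favour: it is convergent and redox-neutral, and one operation delivers the C1 ketone, the nine-methylene spacer and the C10–C11 bond without a Lewis acid.
- Against it here: A3 has a carbonyl group at C13, so the stereocentre is missing and would have to come from enantioselective reduction of a ketone whose two arms differ only in length; no chemical catalyst can be relied on for that. Three aryl methyl ethers would then have to be cleaved with a strong Lewis acid next to the new secondary alcohol. A4, the adduct of a hindered aryl-metal reagent and an easily enolised medium-ring ketone, should also be hard to make and prone to dehydration.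
- Comparison: in speed of building the carbon skeleton and in avoiding a statistical coupling it is the better of the two. On stereocontrol and on the final deprotection it is much weaker, so its apparent step economy would be lost.

Alternative 3: The cut is at C1–C2. NiCl2(1,2-dimethoxyethane) with 4,4'-di-tert-butyl-2,2'-bipyridine and zinc powder would couple the thioester A7, S-(pyridin-2-yl) 2,4,6-tris(benzyloxy)benzenecarbothioate, with the iodide A8, tert-butyl{[(4S)-15-iodopentadecan-4-yl]oxy}dimethylsilane. Low-valent nickel inserts into the acyl–sulfur bond, captures the alkyl radical formed from A8 and eliminates the ketone A6, (13S)-13-[(tert-butyldimethylsilyl)oxy]-1-[2,4,6-tris(benzyloxy)phenyl]hexadecan-1-one.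
- In its favour: the conditions are mild and nearly neutral, no organometallic reagent is prepared beforehand, the ketone cannot over-add, and the cross-selectivity between two different electrophiles is built into the mechanism.
- Against it here: A8 still carries the remote stereocentre at the end of a C15 chain and needs its own sp3–sp3 coupling, so the central problem is only moved. The acyl group of A7 lies between two ortho benzyloxy groups and should react sluggishly at nickel. The arene needs three benzylations and a carboxyl activation beforehand, and two deprotections afterwards.
- Comparison: in cross-selectivity and in keeping the C13–O bond away from Lewis acid it is the better of the two. In mildness of the end-game it is the equal. In step count and in dealing with the real difficulty of the chain it is the weaker.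

Key step: step 5

Assumption: the chain is numbered from the ketone carbon C1 to the methyl carbon C16, the ring carbons are C1' to C6', and 10 is used in its anhydrous form.

## Steps

Step 1
Reactants: 1 methyl 3-oxohexanoate
Product: 2 methyl (3S)-3-hydroxyhexanoate
Conditions: H2 (50 bar), RuCl2[(S)-BINAP] (0.1 mol %), MeOH, 50 °C
Reagents that add atoms: none
Why: Noyori asymmetric hydrogenation of a β-keto ester: the substrate chelates divalent ruthenium through both carbonyl oxygens and the (S)-BINAP ligand admits hydride to one face only, which sets C3 as S (the later C13); the (R)-ligand would give the antipode.

Step 2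
Reactants: 2 methyl (3S)-3-hydroxyhexanoate
Product: 3 (3S)-3-hydroxyhexanoic acid
Conditions: LiOH·H2O (1.5 equiv), THF/H2O (3:1), 0 °C → rt; then 1 M HCl (pH 2), NaCl, EtOAc extraction
Reagents that add atoms: lithium hydroxide, [Li+].[OH-]
Why: Ester saponification by acyl–oxygen cleavage at low temperature; C3 carries no acidic hydrogen and is not touched, and the mild conditions keep retro-aldol cleavage and dehydration away.

Step 3
Reactants: 3 (3S)-3-hydroxyhexanoic acid
Product: 5 (3S)-3-acetoxyhexanoic acid, via acetic (3S)-3-acetoxyhexanoic anhydride 4 (not isolated)
Conditions: AcCl (3 equiv), CH2Cl2, 0 °C → rt; then THF/H2O, rt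
Reagents that add atoms: acetyl chloride, CC(=O)Cl; water, O (its oxygen may end in the carboxyl group when 4 is hydrolysed)
Why: O-Acetylation of the secondary alcohol with an acyl chloride without base, which avoids E1cB loss of acetate; the carboxyl group is acetylated as well to the mixed anhydride 4, which water cleaves back to the acid, and the C3–O bond is never broken, so the configuration is retained.

Step 4
Reactants: 6 dodecanedioic acid
Product: 7 12-(tert-butoxy)-12-oxododecanoic acid
Conditions: Me2NCH(OtBu)2 (1.2 equiv, slow addition), toluene, 90 °C
Reagents that add atoms: N,N-dimethylformamide di-tert-butyl acetal, CN(C)C(OC(C)(C)C)OC(C)(C)C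
Why: Esterification of a carboxylic acid with a formamide di-tert-butyl acetal: the acid protonates the acetal and the carboxylate picks up the tert-butyl cation; with about one equivalent the outcome is statistical, and the half ester is separated from recovered diacid and from diester by extraction and chromatography.

Step 5
Reactants: 5 (3S)-3-acetoxyhexanoic acid; 7 12-(tert-butoxy)-12-oxododecanoic acid
Product: 8 tert-butyl (13S)-13-acetoxyhexadecanoate
Conditions: 5 (1 equiv), 7 (4 equiv), NaOMe (0.05 equiv per acid), MeOH, undivided cell, smooth Pt anode, Pt cathode, constant current 0.3 A cm−2, 35–40 °C, to pH 8; then AcOH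
Reagents that add atoms: none
Why: Both carboxylates are discharged at the smooth platinum anode under high current density, each acyloxy radical loses CO2, and the primary radicals C12 (from 5) and C11 (from 7) combine in the dense radical layer at the surface to form the C11–C12 bond, while the cathode reduces the carboxyl protons to H2. The closest known reaction type is the mixed Kolbe electrolysis of an O-acylated 3-hydroxy acid with a dicarboxylic acid half ester. No ring is closed and no stereocentre is made: C13 was fixed in step 1 and sits next to, not at, the radical carbon, so it cannot racemise. Two selectivities are needed, cross- over homo-coupling and radical over cation chemistry. The first is only statistical, so a fourfold excess of 7 makes nearly every radical from 5 meet a radical from 7, and the two symmetrical dimers differ enough from 8 in size and polarity to be removed by chromatography. The second is secured by the substrate: both radicals are primary with no donor on the radical carbon, the acetoxy group on C13 withdraws electron density, so further oxidation to a carbocation should be slow compared with coupling, and the 1,2-acyloxy shift of the radical from 5 is far slower than dimerisation at the electrode. The run is stopped when the solution turns basic so that methoxide cannot attack the acetate or the tert-butyl ester.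

Step 6
Reactants: 8 tert-butyl (13S)-13-acetoxyhexadecanoate
Product: 9 (13S)-13-acetoxyhexadecanoic acid
Conditions: TFA/CH2Cl2 (1:2), 0 °C → rt; evaporation with toluene
Reagents that add atoms: none
Why: Acidolysis of a tert-butyl ester by alkyl–oxygen cleavage through the tert-butyl cation, lost as isobutene; the secondary acetate has no such low-energy ionisation path and survives, so the two ester groups are told apart cleanly.

Step 7
Reactants: 9 (13S)-13-acetoxyhexadecanoic acid; 10 phloroglucinol (benzene-1,3,5-triol)
Product: 12 (13S)-13-acetoxy-1-(2,4,6-trihydroxyphenyl)hexadecan-1-one, via (13S)-13-acetoxyhexadecanoyl chloride 11 (not isolated)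
Conditions: (COCl)2 (1.3 equiv), DMF (cat.), CH2Cl2, 0 °C → rt, concentrate; then 10 (1.5 equiv), AlCl3 (6 equiv), CH2Cl2/MeNO2, 0 °C → rt; ice/1 M HCl
Reagents that add atoms: none
Why: Acid chloride formation with oxalyl chloride, then Friedel–Crafts C-acylation of 10: its three ring CH positions are equivalent, the aluminium-chelated ketone deactivates the ring against a second acylation, and any aryl ester formed first can be carried to the ketone by Fries rearrangement under the same Lewis acid. The acetate keeps O13 from competing as a nucleophile and, as an unactivated secondary ester at or below room temperature, is not expected to ionise; any acetate lost here only anticipates step 8.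

Step 8
Reactants: 12 (13S)-13-acetoxy-1-(2,4,6-trihydroxyphenyl)hexadecan-1-one
Product: 13 (13S)-13-hydroxy-1-(2,4,6-trihydroxyphenyl)hexadecan-1-one
Conditions: K2CO3 (5 equiv), MeOH (degassed), Ar, rt; then 1 M HCl (pH 3)
Reagents that add atoms: none
Why: Base-mediated transesterification (methanolysis) of the secondary acetate; attack is at the acetyl carbonyl, so C13 keeps its configuration, and the aryl ketone, present as an electron-rich phenolate, is inert to methoxide. Exclusion of oxygen protects the phenolate from autoxidation.

## Compound list

1 | methyl 3-oxohexanoate | CCCC(=O)CC(=O)OC | starting material
2 | methyl (3S)-3-hydroxyhexanoate | CCC[C@H](O)CC(=O)OC | intermediate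
3 | (3S)-3-hydroxyhexanoic acid | CCC[C@H](O)CC(=O)O | intermediate
4 | acetic (3S)-3-acetoxyhexanoic anhydride | CCC[C@H](OC(C)=O)CC(=O)OC(C)=O | intermediate (not isolated)
5 | (3S)-3-acetoxyhexanoic acid | CCC[C@H](OC(C)=O)CC(=O)O | intermediate
6 | dodecanedioic acid | OC(=O)CCCCCCCCCCC(=O)O | starting material
7 | 12-(tert-butoxy)-12-oxododecanoic acid | CC(C)(C)OC(=O)CCCCCCCCCCC(=O)O | intermediate
8 | tert-butyl (13S)-13-acetoxyhexadecanoate | CCC[C@H](OC(C)=O)CCCCCCCCCCCC(=O)OC(C)(C)C | intermediate
9 | (13S)-13-acetoxyhexadecanoic acid | CCC[C@H](OC(C)=O)CCCCCCCCCCCC(=O)O | intermediate
10 | phloroglucinol (benzene-1,3,5-triol) | Oc1cc(O)cc(O)c1 | starting material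
11 | (13S)-13-acetoxyhexadecanoyl chloride | CCC[C@H](OC(C)=O)CCCCCCCCCCCC(=O)Cl | intermediate (not isolated)
12 | (13S)-13-acetoxy-1-(2,4,6-trihydroxyphenyl)hexadecan-1-one | CCC[C@H](OC(C)=O)CCCCCCCCCCCC(=O)c1c(O)cc(O)cc1O | intermediate
13 | (13S)-13-hydroxy-1-(2,4,6-trihydroxyphenyl)hexadecan-1-one | CCC[C@H](O)CCCCCCCCCCCC(=O)c1c(O)cc(O)cc1O | target

## Step count and least certain steps

Total step count: 8. Longest linear sequence: 7 (steps 1, 2, 3, 5, 6, 7, 8); step 4 is a one-step branch.

Step 5 (key step). The most likely failure is loss of 5 to statistical homo-coupling, together with over-oxidation of the C12 radical to a cation (helped by the neighbouring acetoxy group) that is trapped by methanol or loses a proton. A late drift to basic pH would add methanolysis of the acetate. The fallback builds the same C11–C12 bond by polar chemistry, without radicals at the coupling stage; it sets out from 5 and returns at 9. Iododecarboxylation of 5 (PhI(OAc)2, I2, visible light) should give (2S)-1-iodopentan-2-yl acetate F1. K2CO3 in methanol removes the acetyl group and the alkoxide closes to (2S)-2-propyloxirane F2, which is also an article of commerce; the C–O bond at the stereocentre is not touched. The dilithio derivative of commercial undec-10-ynoic acid (n-BuLi, 2 equiv, THF/DMPU) should open F2 at its CH2 terminus to give (13S)-13-hydroxyhexadec-10-ynoic acid F3. Hydrogenation over Pd/C saturates the triple bond to (13S)-13-hydroxyhexadecanoic acid F4. Acetyl chloride and then water, as in step 3, lead through acetic (13S)-13-acetoxyhexadecanoic anhydride F5 to 9.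

Step 7. The most likely failures are O-acylation and double acylation of the very nucleophilic ring, or Lewis-acid attack at the C13 acetate with loss of the protecting group, loss of configuration or alkylation of the arene. The fallback is a Houben–Hoesch acylation, which needs no aluminium halide and uses an electrophile that cannot acylate oxygen or react twice; it sets out from 9 and returns at 12. 9 is converted with 1,1'-carbonyldiimidazole and then ammonia into (13S)-13-acetoxyhexadecanamide F6, which trifluoroacetic anhydride/pyridine dehydrates to (13S)-13-acetoxyhexadecanenitrile F7. Condensation of F7 with 10 in ether saturated with HCl in the presence of ZnCl2 should precipitate (13S)-13-acetoxy-1-(2,4,6-trihydroxyphenyl)hexadecan-1-iminium chloride F8, and warm water hydrolyses it to 12. Any acetate hydrolysed at this point is of no consequence, since step 8 follows.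

Step 3. The most likely failure is β-elimination of acetic acid from the activated carboxyl derivative 4, or incomplete hydrolysis of 4. The fallback masks the carboxyl group first so that it is never activated; it sets out from 3 and returns at 5. Alkylation of the carboxylate (BnBr, KHCO3, DMF) gives benzyl (3S)-3-hydroxyhexanoate F9, acetylation (Ac2O, pyridine, cat. DMAP) gives benzyl (3S)-3-acetoxyhexanoate F10, and hydrogenolysis (H2, Pd/C, EtOAc) releases 5 under neutral conditions.

Step 4. The most likely failure is over-esterification to the diester and a laborious separation of diacid, half ester and diester, which limits the supply of the partner used in excess in step 5. The fallback differentiates the two ends with orthogonal esters and not by statistics; it sets out from 6 and returns at 7. Fischer esterification (MeOH, H2SO4) gives dimethyl dodecanedioate F11. Half-saponification with Ba(OH)2 in methanol, in which the barium salt of the half ester precipitates and is thereby kept from the second hydrolysis, gives after acidification 12-methoxy-12-oxododecanoic acid F12. tert-Butylation of the free carboxyl group (tert-butyl 2,2,2-trichloroacetimidate, cat. BF3·OEt2) gives 1-tert-butyl 12-methyl dodecanedioate F13, and LiOH (1 equiv) in aqueous THF hydrolyses only the methyl ester to return 7.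

## Further compounds

F1 | step 5 | (2S)-1-iodopentan-2-yl acetate | CCC[C@H](OC(C)=O)CI
F2 | step 5 | (2S)-2-propyloxirane | CCC[C@H]1CO1
F3 | step 5 | (13S)-13-hydroxyhexadec-10-ynoic acid | CCC[C@H](O)CC#CCCCCCCCCC(=O)O
F4 | step 5 | (13S)-13-hydroxyhexadecanoic acid | CCC[C@H](O)CCCCCCCCCCCC(=O)O
F5 | step 5 | acetic (13S)-13-acetoxyhexadecanoic anhydride | CCC[C@H](OC(C)=O)CCCCCCCCCCCC(=O)OC(C)=O
F6 | step 7 | (13S)-13-acetoxyhexadecanamide | CCC[C@H](OC(C)=O)CCCCCCCCCCCC(N)=O
F7 | step 7 | (13S)-13-acetoxyhexadecanenitrile | CCC[C@H](OC(C)=O)CCCCCCCCCCCC#N
F8 | step 7 | (13S)-13-acetoxy-1-(2,4,6-trihydroxyphenyl)hexadecan-1-iminium chloride | CCC[C@H](OC(C)=O)CCCCCCCCCCCC(=[NH2+])c1c(O)cc(O)cc1O.[Cl-]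
F9 | step 3 | benzyl (3S)-3-hydroxyhexanoate | CCC[C@H](O)CC(=O)OCc1ccccc1
F10 | step 3 | benzyl (3S)-3-acetoxyhexanoate | CCC[C@H](OC(C)=O)CC(=O)OCc1ccccc1
F11 | step 4 | dimethyl dodecanedioate | COC(=O)CCCCCCCCCCC(=O)OC
F12 | step 4 | 12-methoxy-12-oxododecanoic acid | COC(=O)CCCCCCCCCCC(=O)O
F13 | step 4 | 1-tert-butyl 12-methyl dodecanedioate | COC(=O)CCCCCCCCCCC(=O)OC(C)(C)C
A1 | alternative 1 | (13S)-13-[(tert-butyldimethylsilyl)oxy]-1-(2,4,6-trihydroxyphenyl)hexadecan-1-one | CCC[C@H](O[Si](C)(C)C(C)(C)C)CCCCCCCCCCCC(=O)c1c(O)cc(O)cc1O
A2 | alternative 1 | methyl (19S)-19-[(tert-butyldimethylsilyl)oxy]-3,5,7-trioxodocosanoate | CCC[C@H](O[Si](C)(C)C(C)(C)C)CCCCCCCCCCCC(=O)CC(=O)CC(=O)CC(=O)OC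
A3 | alternative 2 | 1-(2,4,6-trimethoxyphenyl)hexadecane-1,13-dione | CCCC(=O)CCCCCCCCCCCC(=O)c1c(OC)cc(OC)cc1OC
A4 | alternative 2 | 1-(2,4,6-trimethoxyphenyl)cyclodecan-1-ol | COc1cc(OC)c(C2(O)CCCCCCCCC2)c(OC)c1
A5 | alternative 2 | hex-1-en-3-one | CCCC(=O)C=C
A6 | alternative 3 | (13S)-13-[(tert-butyldimethylsilyl)oxy]-1-[2,4,6-tris(benzyloxy)phenyl]hexadecan-1-one | CCC[C@H](O[Si](C)(C)C(C)(C)C)CCCCCCCCCCCC(=O)c1c(OCc2ccccc2)cc(OCc2ccccc2)cc1OCc1ccccc1
A7 | alternative 3 | S-(pyridin-2-yl) 2,4,6-tris(benzyloxy)benzenecarbothioate | O=C(Sc1ccccn1)c1c(OCc2ccccc2)cc(OCc2ccccc2)cc1OCc1ccccc1
A8 | alternative 3 | tert-butyl{[(4S)-15-iodopentadecan-4-yl]oxy}dimethylsilane | CCC[C@H](O[Si](C)(C)C(C)(C)C)CCCCCCCCCCCI
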